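**Strategy.** The flavanone unit is cut across ring C at O1–C2 and C4–C4a. Ring A is a phloroglucinol ring, so its C4a–H (flanked by oxygen-bearing carbons) and the adjacent phenolic O1 form a C,O-dinucleophile that can take up a cinnamoyl unit as the matching dielectrophile (acyl carbon C4, β-carbon C2). The key step does this in one pot: magnesium-templated ortho-acylation of a flavonyl-substituted 3,5-bis(benzyloxy)phenol with 4-(benzyloxy)cinnamoyl chloride, then oxa-Michael closure, giving ring C and C2. The precursor is a symmetrical biaryl made by Suzuki coupling; its benzyl ethers leave one free oxygen and so fix the C6 linkage. C2 is then resolved by transfer hydrogenation.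

Key step: step 7

Remarks on the chemistry:
- The starting trimethoxyflavone, 3,5-bis(benzyloxy)phenol and 4-(benzyloxy)cinnamic acid are taken as commercial.
- The target carries no descriptor for the axis between C3 of the flavone unit and C6 of the flavanone unit. It is treated as not configurationally defined, and slowly rotating rotamers of the benzylated flavanone intermediates are carried as mixtures.
- The target is the (2R)-flavanone (C2 priorities O1 > aryl > C3 > H).

Step 1
Reactants: 1 5,7-dimethoxy-2-(4-methoxyphenyl)-4H-chromen-4-one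
Product: 3 3-iodo-5,7-dimethoxy-2-(4-methoxyphenyl)-4H-chromen-4-one, via 3-lithiochromone 2 (not isolated)
Conditions: LiN(i-Pr)2 (1.2 equiv), THF, −78 °C; then I2, −78 → −40 °C
Reagents that add atoms: iodine, [I][I]
Why: Deprotonation of the vinylic C3–H next to the carbonyl (C3 lithiation of a flavone) gives a vinyllithium that iodine should trap at low temperature before it can ring-open.

Step 2
Reactants: 3 3-iodo-5,7-dimethoxy-2-(4-methoxyphenyl)-4H-chromen-4-one
Product: 4 5-hydroxy-3-iodo-7-methoxy-2-(4-methoxyphenyl)-4H-chromen-4-one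
Conditions: BCl3 (2 equiv), CH2Cl2, −78 → 0 °C; H2O
Reagents that add atoms: none
Why: Chelation of boron between the C4 carbonyl and the peri 5-methoxy oxygen should make this Lewis-acid O-demethylation selective, leaving the 7- and 4'-methyl ethers and the vinyl iodide untouched.

Step 3
Reactants: 5 3,5-bis(benzyloxy)phenol
Product: 6 [3,5-bis(benzyloxy)phenoxy]tri(propan-2-yl)silane
Conditions: i-Pr3SiCl, imidazole, DMF, rt
Reagents that add atoms: chlorotri(propan-2-yl)silane, CC(C)[Si](Cl)(C(C)C)C(C)C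
Why: Routine silylation masks the acidic phenol, and the bulky, poorly coordinating silyl ether shields its two neighbouring positions so that the next metalation goes between the benzyloxy groups.

Step 4
Reactants: 6 [3,5-bis(benzyloxy)phenoxy]tri(propan-2-yl)silane
Product: 8 2-[2,6-bis(benzyloxy)-4-{[tri(propan-2-yl)silyl]oxy}phenyl]-4,4,5,5-tetramethyl-1,3,2-dioxaborolane, via aryllithium 7 (not isolated)
Conditions: n-BuLi (1.2 equiv), THF, 0 °C; then i-PrOBpin, −78 °C → rt; aq. NH4Cl
Reagents that add atoms: 2-isopropoxy-4,4,5,5-tetramethyl-1,3,2-dioxaborolane, CC(C)OB1OC(C)(C)C(C)(C)O1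
Why: Directed ortho-metalation should take place at the C–H flanked by the two benzyloxy groups, and the aryllithium is then borylated.

Step 5
Reactants: 4 5-hydroxy-3-iodo-7-methoxy-2-(4-methoxyphenyl)-4H-chromen-4-one; 8 2-[2,6-bis(benzyloxy)-4-{[tri(propan-2-yl)silyl]oxy}phenyl]-4,4,5,5-tetramethyl-1,3,2-dioxaborolane
Product: 10 3-[2,6-bis(benzyloxy)-4-hydroxyphenyl]-5-hydroxy-7-methoxy-2-(4-methoxyphenyl)-4H-chromen-4-one, via silyl ether 9 (not isolated)
Conditions: Pd(OAc)2 (5 mol %), SPhos (2-dicyclohexylphosphino-2',6'-dimethoxybiphenyl, 10 mol %), K3PO4, toluene/H2O (10:1), 90 °C; then Bu4NF, THF, 0 °C → rt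
Reagents that add atoms: none
Why: Suzuki coupling with an electron-rich biaryl dialkylphosphine, a ligand class suited to joining di-ortho-alkoxy arylboron reagents to hindered halides, forms the C3–aryl bond (the free chelated 5-OH is tolerated), and fluoride then cleaves the aryl silyl ether.

Step 6
Reactants: 11 (E)-3-[4-(benzyloxy)phenyl]prop-2-enoic acid
Product: 12 (E)-3-[4-(benzyloxy)phenyl]prop-2-enoyl chloride
Conditions: (COCl)2, DMF (cat.), CH2Cl2, 0 °C → rt
Reagents that add atoms: oxalyl chloride, O=C(Cl)C(Cl)=O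
Why: Standard acid chloride formation via the chloroiminium catalyst, used crude after evaporation.

Step 7
Reactants: 10 3-[2,6-bis(benzyloxy)-4-hydroxyphenyl]-5-hydroxy-7-methoxy-2-(4-methoxyphenyl)-4H-chromen-4-one; 12 (E)-3-[4-(benzyloxy)phenyl]prop-2-enoyl chloride
Product: 15 racemic 5,7-bis(benzyloxy)-2-[4-(benzyloxy)phenyl]-6-[5-hydroxy-7-methoxy-2-(4-methoxyphenyl)-4-oxo-4H-chromen-3-yl]-2,3-dihydro-4H-chromen-4-one, via bis(bromomagnesium) phenoxide 13 (not isolated), via 2'-hydroxychalcone 14 (not isolated)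
Conditions: EtMgBr (2.05 equiv), toluene/THF (10:1), 0 °C; 12, toluene, rt → 60 °C; then AcOH, NaOAc, EtOH, 70 °C (same flask)
Reagents that add atoms: none
Why: EtMgBr turns both phenols of 10 into bromomagnesium phenoxides (13); in toluene the acid chloride binds to magnesium at the oxygen of the benzyloxy-flanked ring and is delivered through a six-membered chelate to the adjacent ring carbon (the later C4a), any aryl ester formed by O-acylation being expected to converge on the same ketone by acyl transfer on warming, and after the AcOH quench acetate-mediated conjugate addition of that same oxygen (the later O1) to the enone of 14 closes the ring. The closest known chemistry is the ortho-C-acylation of bromomagnesium phenoxides by acyl chlorides, joined to the classical one-pot Friedel–Crafts acylation/oxa-Michael synthesis of 5,7-dioxygenated flavanones from phloroglucinols and cinnamoyl chlorides. Ring C closes by a 6-endo-trig oxa-Michael addition. C2 is formed here without control, as the racemate, and its configuration is set in step 8 by the chiral catalyst. The step needs attack at the acyl carbon by ring carbon instead of O-acylation or attack at the β-carbon (which would lead to a 4-aryl-dihydrocoumarin): the acid-free, magnesium-templated conditions and the acid chloride should secure this, and the two open ring positions are equivalent so only one ketone can form. It also needs the right oxygen to close the ring: only the oxygen para to the flavone is free, the two ortho oxygens being benzyl ethers, so the 6-linked flavanone forms and the 8-linked isomer cannot.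

Step 8
Reactants: 15 racemic 5,7-bis(benzyloxy)-2-[4-(benzyloxy)phenyl]-6-[5-hydroxy-7-methoxy-2-(4-methoxyphenyl)-4-oxo-4H-chromen-3-yl]-2,3-dihydro-4H-chromen-4-one
Product: 16 (2R)-5,7-bis(benzyloxy)-2-[4-(benzyloxy)phenyl]-6-[5-hydroxy-7-methoxy-2-(4-methoxyphenyl)-4-oxo-4H-chromen-3-yl]-2,3-dihydro-4H-chromen-4-one
Conditions: RuCl(p-cymene)[(S,S)-TsDPEN] (3 mol %), HCO2H/Et3N (5:2), EtOAc, rt, stopped slightly beyond half conversion; chromatography
Reagents that add atoms: none
Why: Kinetic resolution by asymmetric transfer hydrogenation: the (S,S)-catalyst should deliver hydride to C4 to give a (4S)-carbinol (as with chroman-4-one), which only the (2S)-ketone can do along the favoured path to the cis-flavan-4-ol, so the (2R)-ketone is left and its configuration is fixed by the catalyst.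

Step 9
Reactants: 16 (2R)-5,7-bis(benzyloxy)-2-[4-(benzyloxy)phenyl]-6-[5-hydroxy-7-methoxy-2-(4-methoxyphenyl)-4-oxo-4H-chromen-3-yl]-2,3-dihydro-4H-chromen-4-one
Product: 17 (2R)-5,7-dihydroxy-2-(4-hydroxyphenyl)-6-[5-hydroxy-7-methoxy-2-(4-methoxyphenyl)-4-oxo-4H-chromen-3-yl]-2,3-dihydro-4H-chromen-4-one (CNP0292254.1)
Conditions: H2 (1 atm), Pd/C (10 % Pd), EtOAc/MeOH, rt
Reagents that add atoms: none
Why: Hydrogenolysis of the three aryl benzyl ethers is neutral, so it avoids the base-induced ring opening (retro-oxa-Michael) that would racemise C2, and the methyl ethers and both pyranone rings should be left intact.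

**Compound list**

1 | 5,7-dimethoxy-2-(4-methoxyphenyl)-4H-chromen-4-one | COc1ccc(-c2cc(=O)c3c(OC)cc(OC)cc3o2)cc1 | starting material
2 | 3-lithio-5,7-dimethoxy-2-(4-methoxyphenyl)-4H-chromen-4-one | COc1ccc(-c2oc3cc(OC)cc(OC)c3c(=O)c2[Li])cc1 | intermediate
3 | 3-iodo-5,7-dimethoxy-2-(4-methoxyphenyl)-4H-chromen-4-one | COc1ccc(-c2oc3cc(OC)cc(OC)c3c(=O)c2I)cc1 | intermediate
4 | 5-hydroxy-3-iodo-7-methoxy-2-(4-methoxyphenyl)-4H-chromen-4-one | COc1ccc(-c2oc3cc(OC)cc(O)c3c(=O)c2I)cc1 | intermediate
5 | 3,5-bis(benzyloxy)phenol | Oc1cc(OCc2ccccc2)cc(OCc2ccccc2)c1 | starting material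
6 | [3,5-bis(benzyloxy)phenoxy]tri(propan-2-yl)silane | CC(C)[Si](Oc1cc(OCc2ccccc2)cc(OCc2ccccc2)c1)(C(C)C)C(C)C | intermediate
7 | [2,6-bis(benzyloxy)-4-{[tri(propan-2-yl)silyl]oxy}phenyl]lithium | [Li]c1c(OCc2ccccc2)cc(O[Si](C(C)C)(C(C)C)C(C)C)cc1OCc1ccccc1 | intermediate
8 | 2-[2,6-bis(benzyloxy)-4-{[tri(propan-2-yl)silyl]oxy}phenyl]-4,4,5,5-tetramethyl-1,3,2-dioxaborolane | CC1(C)OB(OC1(C)C)c1c(OCc2ccccc2)cc(O[Si](C(C)C)(C(C)C)C(C)C)cc1OCc1ccccc1 | intermediate
9 | 3-[2,6-bis(benzyloxy)-4-{[tri(propan-2-yl)silyl]oxy}phenyl]-5-hydroxy-7-methoxy-2-(4-methoxyphenyl)-4H-chromen-4-one | COc1ccc(-c2oc3cc(OC)cc(O)c3c(=O)c2-c2c(OCc3ccccc3)cc(O[Si](C(C)C)(C(C)C)C(C)C)cc2OCc2ccccc2)cc1 | intermediate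
10 | 3-[2,6-bis(benzyloxy)-4-hydroxyphenyl]-5-hydroxy-7-methoxy-2-(4-methoxyphenyl)-4H-chromen-4-one | COc1ccc(-c2oc3cc(OC)cc(O)c3c(=O)c2-c2c(OCc3ccccc3)cc(O)cc2OCc2ccccc2)cc1 | intermediate
11 | (E)-3-[4-(benzyloxy)phenyl]prop-2-enoic acid | OC(=O)/C=C/c1ccc(OCc2ccccc2)cc1 | starting material
12 | (E)-3-[4-(benzyloxy)phenyl]prop-2-enoyl chloride | ClC(=O)/C=C/c1ccc(OCc2ccccc2)cc1 | intermediate
13 | bis(bromomagnesium) phenoxide of 10 | COc1ccc(-c2oc3cc(OC)cc(O[Mg]Br)c3c(=O)c2-c2c(OCc3ccccc3)cc(O[Mg]Br)cc2OCc2ccccc2)cc1 | intermediate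
14 | 3-{2,6-bis(benzyloxy)-3-[(E)-3-(4-(benzyloxy)phenyl)prop-2-enoyl]-4-hydroxyphenyl}-5-hydroxy-7-methoxy-2-(4-methoxyphenyl)-4H-chromen-4-one | COc1ccc(-c2oc3cc(OC)cc(O)c3c(=O)c2-c2c(OCc3ccccc3)c(C(=O)/C=C/c3ccc(OCc4ccccc4)cc3)c(O)cc2OCc2ccccc2)cc1 | intermediate
15 | racemic 5,7-bis(benzyloxy)-2-[4-(benzyloxy)phenyl]-6-[5-hydroxy-7-methoxy-2-(4-methoxyphenyl)-4-oxo-4H-chromen-3-yl]-2,3-dihydro-4H-chromen-4-one | COc1ccc(-c2oc3cc(OC)cc(O)c3c(=O)c2-c2c(OCc3ccccc3)cc3c(c2OCc2ccccc2)C(=O)CC(c2ccc(OCc4ccccc4)cc2)O3)cc1 | intermediate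
16 | (2R)-5,7-bis(benzyloxy)-2-[4-(benzyloxy)phenyl]-6-[5-hydroxy-7-methoxy-2-(4-methoxyphenyl)-4-oxo-4H-chromen-3-yl]-2,3-dihydro-4H-chromen-4-one | COc1ccc(-c2oc3cc(OC)cc(O)c3c(=O)c2-c2c(OCc3ccccc3)cc3c(c2OCc2ccccc2)C(=O)C[C@H](c2ccc(OCc4ccccc4)cc2)O3)cc1 | intermediate
17 | (2R)-5,7-dihydroxy-2-(4-hydroxyphenyl)-6-[5-hydroxy-7-methoxy-2-(4-methoxyphenyl)-4-oxo-4H-chromen-3-yl]-2,3-dihydro-4H-chromen-4-one | COc1ccc(-c2oc3cc(OC)cc(O)c3c(=O)c2-c2c(O)cc3c(c2O)C(=O)C[C@H](c2ccc(O)cc2)O3)cc1 | target

**Step count and risks**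

Total steps: 9. Longest linear sequence: 6 steps (steps 1, 2, 5, 7, 8, 9; the branch through steps 3, 4, 5, 7, 8, 9 is equally long).

Steps most likely to fail:

1. Step 7. O-acylation of the magnesium phenoxide may outrun C-acylation and the resulting aryl ester may not pass its acyl group on to carbon, or ring closure of the chelated chalcone may stay incomplete. Fallback (stepwise Claisen–Schmidt construction): starting from 10, Friedel–Crafts acetylation (AcOH, (CF3CO)2O, CH2Cl2, 0 °C → rt; then K2CO3, MeOH to free the phenols) would give 3-[3-acetyl-2,6-bis(benzyloxy)-4-hydroxyphenyl]-5-hydroxy-7-methoxy-2-(4-methoxyphenyl)-4H-chromen-4-one F1. Aldol condensation of this ketone with commercial 4-(benzyloxy)benzaldehyde (KOH, EtOH/THF, rt) would give chalcone 14, which is cyclised as in step 7 (NaOAc, EtOH, 70 °C), so the route is rejoined at 15.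

2. Step 8. The rate difference between the two enantiomers may be too small, or reduction may stall, because the C4 carbonyl is flanked by the 5-benzyloxy group and a hindered biaryl axis whose rotamers may respond differently to the catalyst. Fallback (enantioselective reduction in place of resolution): starting from 15, dehydrogenation (I2 (cat.), DMSO, 120 °C) would give 5,7-bis(benzyloxy)-2-[4-(benzyloxy)phenyl]-6-[5-hydroxy-7-methoxy-2-(4-methoxyphenyl)-4-oxo-4H-chromen-3-yl]-4H-chromen-4-one F2. Copper hydride catalysed asymmetric conjugate reduction of its trisubstituted 2-aryl chromone double bond would follow (Cu(OAc)2, DTBM-SEGPHOS, (EtO)2MeSiH, t-BuOH as proton source, toluene, rt). The ligand enantiomer is chosen to give the 2R ketone, to be assigned on a model flavone. The tetrasubstituted, doubly arylated double bond of the other chromone should not react. The route is rejoined at 16.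

3. Step 5. Transmetalation at the doubly ortho-substituted boronate may be slow, so that protodeboronation wins and the four-fold ortho-substituted axis does not form. Fallback (zinc in place of boron, no base-mediated transmetalation): starting from 6, the aryllithium 7 is made as in step 4 and treated with ZnCl2 to give [2,6-bis(benzyloxy)-4-{[tri(propan-2-yl)silyl]oxy}phenyl]zinc chloride F3. Iodide 4 is converted with NaH into sodium 3-iodo-7-methoxy-2-(4-methoxyphenyl)-4-oxo-4H-chromen-5-olate F4. Negishi coupling of the two (Pd2(dba)3, RuPhos, THF, 65 °C) would give, after aqueous work-up, silyl ether 9, where the route is rejoined (then Bu4NF to 10).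

Further compounds
F1 | step 7 | 3-[3-acetyl-2,6-bis(benzyloxy)-4-hydroxyphenyl]-5-hydroxy-7-methoxy-2-(4-methoxyphenyl)-4H-chromen-4-one | COc1ccc(-c2oc3cc(OC)cc(O)c3c(=O)c2-c2c(OCc3ccccc3)c(C(C)=O)c(O)cc2OCc2ccccc2)cc1
F2 | step 8 | 5,7-bis(benzyloxy)-2-[4-(benzyloxy)phenyl]-6-[5-hydroxy-7-methoxy-2-(4-methoxyphenyl)-4-oxo-4H-chromen-3-yl]-4H-chromen-4-one | COc1ccc(-c2oc3cc(OC)cc(O)c3c(=O)c2-c2c(OCc3ccccc3)cc3oc(-c4ccc(OCc5ccccc5)cc4)cc(=O)c3c2OCc2ccccc2)cc1
F3 | step 5 | [2,6-bis(benzyloxy)-4-{[tri(propan-2-yl)silyl]oxy}phenyl]zinc chloride | Cl[Zn]c1c(OCc2ccccc2)cc(O[Si](C(C)C)(C(C)C)C(C)C)cc1OCc1ccccc1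
F4 | step 5 | sodium 3-iodo-7-methoxy-2-(4-methoxyphenyl)-4-oxo-4H-chromen-5-olate | COc1ccc(-c2oc3cc(OC)cc([O-])c3c(=O)c2I)cc1.[Na+]
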